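- oak: starting material 0.50 M; the very flask that is asked about, followed so far
- flask: starting material 0.50 M; time 15 d

oak run (percent of the starting material charged)

| time / d | target / % | isomer of the product / % | starting material / % |
|---|---|---|---|
| 0.250 | 42.7 | 51.0 | 3.5 |
| 0.417 | 45.3 | 52.8 | 0.3 |
| 0.625 | 45.0 | 53.5 | 0 |
| 1.04 | 45.4 | 53.0 | 0 |
| 1.67 | 45.0 | 52.9 | 0.2 |
| 3.00 | 45.1 | 52.6 | 0 |

(standard deviation of a reading: 0.3 percentage points)

- a reading or a percentage of target counts all its forms, free or not

1. share of target in target plus isomer of the product at 8.0 min
2. share of target in target plus isomer of the product at 8.0 h
3. share of target in target plus isomer of the product at 15 d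

In the oak flask one ratio holds still within the scatter of the readings while the starting material falls: the share of target in target plus isomer of the product, the selectivity of this flask. The readings from 0.625 d on put it at 46.0%, called S here, and single readings give 45.6% at 0.250 d and 46.2% at 3.00 d, with a scatter of 0.3 percentage points on each amount read.

Two extreme flasks can be solved in the head. If the products arise side by side at a fixed ratio and never exchange, which is kinetic control, the share is frozen from the first conversion and stands at S at 8.0 min, 8.0 h and 15 d alike. If they reach equilibrium before the first reading at 0.250 d, which is thermodynamic control, S is their equilibrium, so 8.0 h and 15 d still give S, but 8.0 min may lie elsewhere, for it falls well inside the half-life of the starting material, 1.24 h as read from the first reading. Between them lies slow exchange, which shows as a drift, and these readings show no clear one, so my reckoning puts S at all three times, with the loosest hold at 8.0 min, which no reading reaches.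

The forecast gives 46%, 46% and 46.3%, the last a little above S, and it grants for the early time that “fast product interconversion or an early kinetic ratio cannot be excluded”.

The simulation gives 45.8%, 45.8% and 45.8%, so the forecast is right within its tolerance, and the share in the oak flask stands still from 8.0 min to 15 d.

    other conformer ⇌ third conformer (K = 0.0358, k = 0.00345 min⁻¹)
    crystals ⇌ target, rate k2*(cs2 - [target]) while solid is left; crystals form when [target] > cs2 (solubility = 0.170 M, k = 0.0208 min⁻¹)
    other conformer → isomer of the product (k = 0.0127 min⁻¹)
    starting material → target (k = 0.00585 min⁻¹)
    third conformer → third product (k = 0.0154 min⁻¹)
    starting material ⇌ other conformer, settled at all times (K = 0.545)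

Target forms from starting material at 0.00585 min⁻¹, while isomer of the product forms from other conformer, which stands at 0.545 times the starting material, at 0.00692 min⁻¹ reckoned on the starting material, the larger of the two. That comparison holds no concentration and gives a share of 45.8%. For a neighbour flask with 0.20 M of starting material, S gives 46.0% again, and that flask computes to 45.8%, 45.8% and 45.8%, with crystals at 0% at 15.0 d against 10.9% in the flask with 0.50 M, where they count as target.

(The data come from a simulation for an exercise; the scatter is artificial.)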